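The numbers in the tables are calculated with constants of no real substance; the scatter is artificial.

Amounts first: the highest reading of dissolved substrate in the earlier runs is 16 % of the charge, in birch, and the reckoning below counts target from how much of it stands in solution and for how long.

| flask | solid substrate | reagent | protic impurity | remark | time |
|---|---|---|---|---|---|
| alder | 0.50 M | 1.5 equiv | 0.50 M | run made earlier |  |
| oak | 0.50 M | 2.4 equiv | 0.50 M | run made earlier |  |
| birch | 0.50 M | 1.1 equiv | 0.75 M | run made earlier |  |
| flask | 0.50 M | 1.10 equiv | 0.500 M |  | 2.5 h |

| run | time / min | target / % | dissolved substrate / % |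
|---|---|---|---|
| alder | 8.00 | 0 | 7 |
| alder | 15.0 | 2 | 10 |
| alder | 25.0 | 1 | 13 |
| alder | 50.0 | 12 | 10 |
| alder | 90.0 | 18 | 4 |
| oak | 8.00 | 1 | 5 |
| oak | 15.0 | 1 | 4 |
| oak | 25.0 | 6 | 10 |
| oak | 50.0 | 14 | 11 |
| oak | 90.0 | 23 | 3 |
| birch | 8.00 | 2 | 8 |
| birch | 25.0 | 4 | 16 |
| birch | 40.0 | 6 | 10 |
| birch | 60.0 | 5 | 8 |
| birch | 90.0 | 10 | 4 |

(standard deviation of a reading: 1.5 percentage points)

- solid substrate is a solid; its amount is given per volume of the solution
- at the start none of the solid substrate is in solution
- dissolved substrate means what is dissolved; the solid is not counted in it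

1. how much target there is at 2.5 h, in percent of the solid substrate charged
2. concentration of dissolved substrate in solution at 2.5 h, in percent of saturation

1. Exposure here means the area under the dissolved-substrate readings, as fraction of the charge times hours, starting from zero: up to its last reading the alder run gives 0.128 h, and the oak run 0.111 h.

2. Target over exposure reads 1.40 h⁻¹ in alder and 2.08 h⁻¹ in oak, a ratio of 1.49 against 1.60 in reagent, so the readings are taken as proportional to reagent and scaled to the flask's 1.10 equiv: 0.991 h⁻¹. This is the capture rate, the fraction of dissolved substrate turned into target per hour, a pseudo-first-order constant, with a half-life of 0.700 h.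

3. The flask shares alder's impurity, so this reckoning borrows alder's exposure for it, and that is the weak link, as alder holds more reagent than the flask. Beyond alder's last reading of dissolved substrate, 4 %, decay at the capture rate is estimated to add 0.0254 h and to end near 1.49 %.

4. Joined, the estimated exposure is 0.154 h, so the estimate of target is 15.2 %. Saturation is taken at or above the highest reading, 16 %, which gives an estimate for the flask of about or under 9.28 % of saturation.

The forecast, differing from this reckoning, says 14 % and 12 %, holding that “it should fall just above birch”.

The flask gives 17.0 % of target and 5.24 % of saturation.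

    solid substrate + protic impurity → quenched substrate (k = 15.2 M⁻¹ h⁻¹)
    dissolved substrate + reagent → target (k = 1.80 M⁻¹ h⁻¹)
    solid substrate ⇌ dissolved substrate, rate k3*(cs3 - [dissolved substrate]) while solid is left; crystals form when [dissolved substrate] > cs3 (solubility = 0.210 M, k = 1.15 h⁻¹)
    2 dissolved substrate → side product (k = 3.62 M⁻¹ h⁻¹)

Reforged, the weak link reads backward: 17.0 % over the capture rate makes the flask's exposure 0.172 h, longer than the borrowed 0.154 h. The neighbour flask, with 0.280 equiv of reagent, about a quarter of the flask's, has a capture rate of 0.252 h⁻¹, which on the flask's exposure makes 4.33 % of target. That neighbour holds 6.22 % of target, an exposure of 0.247 h, with 6.51 % still dissolved and 12.8 % as side product.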